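## The problem

Target 19 is a cyclobutane whose ring carbons carry, in alternation, two 3,4-dimethoxyphenyl groups and two carbonyl groups, each carbonyl being the exocyclic half of an imide with 5,6-dihydropyridin-2(1H)-one. The substitution is 1α,2α,3β,4β: the aryl groups are trans to each other across the ring, so are the acyl groups, and every acyl-bearing carbon is cis to one aryl neighbour and trans to the other. The molecule has an inversion centre and is achiral, so only relative configuration must be controlled and racemic intermediates suffice. Because the arrangement is not all-trans, equilibration cannot deliver it; each centre has to be set by a stereospecific event, and the two carbonyl-bearing carbons, epimerisable once they sit α to an imide, are best held below the carboxyl oxidation level until the end. The N-acyl lactam is an acyl donor and a Michael acceptor that will not survive alkoxides, organolithiums or hydride, so both C–N bonds come last. The electron-rich arenes restrict the oxidants and make β-aryl cations easy to form. The feature that opens the key step is that every ring bond joins a benzylic carbon to a carbonyl-bearing carbon. For the ring bond across which aryl and acyl are trans, the benzylic carbon can be a C–Cu centre born from an (E)-styrene and its partner a sulfonate-bearing carbinol carbon, while the boron delivered in the same addition marks the second carbonyl-bearing carbon, cis to that aryl group, and the aryl-bearing centre already in the chain steers the face of addition.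

## Retrosynthesis

**19 ⇒ 16 + 2 × 17.** Both imide N–C(O) bonds are cut. No earlier intermediate could carry the unsaturated imides through base, organometallic or fluoride steps, so this cut must be the last one. It removes both sensitive rings and leaves the centrosymmetric diacid 16 and two molecules of the commercial lactam 17. The forward step is a double N-acylation through dichloride 18 that must not epimerise the α-carbons, hence base-free conditions.

**16 ⇒ 15 ⇒ 14.** Both carboxyl groups are traced to primary alcohols (diol 15), one of them masked as a silyl ether in 14. Carbons at the CH2O level cannot epimerise and tolerate alkoxide and organolithium reagents. The trans-1,3 relation of the arms excludes lactol formation during oxidation. The forward oxidation has to spare the veratryl rings.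

**14 ⇒ 12.** The exocyclic C–CH2OH bond is cut back to a C–B bond. One-carbon homologation of a boronic ester proceeds with retention, so boron in 12 stands exactly where the second carboxyl carbon must end. Direct carboxylation of a C–Cu or C–B bond at this hindered position is less dependable.

**12 ⇒ 9 + 10 (key disconnection).** The ring bond between the benzylic carbon and the silyloxymethyl-bearing carbon is cut together with the C–B bond. This turns the four-centre ring into an open chain (9) with two stereocentres and one E alkene, plus bis(pinacolato)diboron 10. Cutting two ring bonds at once ([2+2]) would leave head-to-tail regiochemistry and the anti arrangement to a photochemical event. The chosen cut encodes them in connectivity, alkene geometry and one carbinol configuration. The forward reaction must deliver regioselective syn borylcupration, face selection by the allylic stereocentre, and SN2 closure at a hindered secondary mesylate in competition with elimination. The oxygenated arm is an ether, so the carbon beside the mesylate has no acidic C–H. A tert-butyldimethylsilyl ether is chosen because aldehyde 6 is a catalogue compound and the group survives KOtBu and LiCH2Cl.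

**9 ⇒ 8 ⇒ 5 + 6.** The mesylate comes from alcohol 8 with retention. In 8 the C2–C3 bond is cut to a 1,3-diarylallyl nucleophile (from acetate 5) and silyloxyacetaldehyde 6. The allyl unit is symmetrical, so no regiochemical question arises, and a closed chair transition state gives the required 2,3-anti isomer directly. A glycolate ester-enolate Claisen rearrangement would make the same bond but gives the 2,3-syn series. It would then need a carbinol inversion beside an electron-rich aryl-bearing carbon, plus reduction and protecting-group exchange, several steps more.

**5 ⇒ 4 ⇒ 3 ⇒ 1 + 2.** Acetate 5 comes from allylic alcohol 4, this from chalcone 3 by 1,2-reduction, and 3 from the crossed aldol condensation of aldehyde 1 with ketone 2. Both arenes are bought with their methoxy groups in place.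

## Roads not taken

**Alternative 1:** The cut is at both imide C–N bonds of a ring that is bought, cyclobutane-1,2,3,4-tetracarboxylic dianhydride A1 (cis,trans,cis). In the forward key step two equivalents of lactam 17, deprotonated with a lithium base, would open both anhydride rings to give the bis-imide diacid A2.
- Merits: the ring, its α,α,β,β framework and both sensitive imides arrive in one step, so this is far shorter than the plan adopted here.
- Weak points: the second anhydride can open at either carbonyl, so the 1,3-bis-imide competes with its 1,2-isomer without an evident bias. Both carboxyl groups of A2 must then be exchanged for aryl groups with retention. Decarboxylative arylation passes through cyclobutyl radicals flanked by one cis and one trans neighbour, which offers no facial control, and it would expose the enone imides to nickel and arylmetal reagents.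
- Comparison: Alternative 1 wins clearly on step count. The chosen route sets against it that each aryl-bearing centre is fixed by a defined event (chair allylation, syn addition) and that the imides never meet an organometallic reagent.

**Alternative 2:** The cut is at four C–C bonds of the two arenes. A cyclobutane core is bought and elaborated to dimethyl 2,4-bis[(E)-2-nitrovinyl]cyclobutane-1,3-dicarboxylate A3, which would undergo two thermal Diels–Alder reactions with 2,3-dimethoxybuta-1,3-diene A4 to give bis(nitrocyclohexenyl) adduct A5. Loss of nitrous acid and dehydrogenation would then aromatise both rings, and ester hydrolysis would join the present route at 16.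
- Merits: the cycloaddition is probably more reliable than the key step chosen here. The symmetric diene removes regiochemistry and the transient stereocentres do not matter.
- Weak points: the stereochemical problem is only moved into the preparation of A3, which needs four carbon substituents on the ring in the correct array and 1,3-differentiation. The Henry-type and elimination steps use base beside epimerisable ester centres, and the enol ethers in A5 are acid-labile. The sequence is long.
- Comparison: the chosen plan buys both arenes finished and spends its steps on the ring, which is where the difficulty lies.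

**Alternative 3:** The cut is at two opposite ring bonds. Two molecules of 6,7-dimethoxycoumarin A6 would undergo benzophenone-sensitised [2+2] photodimerisation to the anti head-to-tail dimer A7. Lactone opening, removal of both phenolic oxygens (triflation, reduction) and imide formation would follow.
- Merits: one step closes the ring and sets all four centres, and the cis-fused lactones guarantee the aryl–carbonyl cis relations. If the dimerisation were selective this road would be about four steps shorter than the one chosen.
- Weak points: triplet-sensitised coumarin dimerisation favours the anti head-to-head dimer, so A7 would at best be a minor isomer needing separation. The electron-rich chromophore may sensitise poorly. Excising two phenol oxygens costs steps that add nothing to the skeleton.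
- Comparison: the chosen plan fixes head-to-tail connectivity by construction and needs no photoproduct separation. It is longer and rests on a facial preference that is predicted, not proven.

Key step: step 6

Remark on the chemistry: the target is achiral (inversion centre). Compounds 4, 5 and 7–14 are racemates, and their SMILES show one enantiomer only to define relative configuration.

## Route

Step 1
Reactants: 1 3,4-dimethoxybenzaldehyde; 2 3,4-dimethoxyacetophenone
Product: 3 (E)-1,3-bis(3,4-dimethoxyphenyl)prop-2-en-1-one
Conditions: NaOH (aq), EtOH, rt
Reagents that add atoms: none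
Why: Claisen–Schmidt (crossed aldol) condensation; the enolate of 2 adds to non-enolisable 1 and the aldol dehydrates in situ to the conjugated enone with the thermodynamic E geometry.

Step 2
Reactants: 3 (E)-1,3-bis(3,4-dimethoxyphenyl)prop-2-en-1-one
Product: 4 (E)-1,3-bis(3,4-dimethoxyphenyl)prop-2-en-1-ol (racemic)
Conditions: NaBH4, CeCl3·7H2O, MeOH, 0 °C
Reagents that add atoms: none
Why: Luche reduction; CeCl3 directs hydride to the carbonyl carbon (1,2-reduction) and leaves the styrene and its geometry intact. The new carbinol centre is racemic and is erased in step 4.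

Step 3
Reactants: 4 (E)-1,3-bis(3,4-dimethoxyphenyl)prop-2-en-1-ol
Product: 5 (E)-1,3-bis(3,4-dimethoxyphenyl)allyl acetate (racemic)
Conditions: Ac2O, Et3N, DMAP (cat.), CH2Cl2, 0 °C
Reagents that add atoms: acetic anhydride, CC(=O)OC(C)=O
Why: DMAP-catalysed acetylation of a secondary alcohol; the weakly basic, aprotic medium avoids ionisation of the electron-rich, doubly activated allylic system.

Step 4
Reactants: 5 (E)-1,3-bis(3,4-dimethoxyphenyl)allyl acetate; 6 (tert-butyldimethylsilyloxy)acetaldehyde
Product: 8 (2R*,3S*,4E)-1-[(tert-butyldimethylsilyl)oxy]-3,5-bis(3,4-dimethoxyphenyl)pent-4-en-2-ol (racemic; 2,3-anti), via ethyl(1,3-diarylallyl)zinc 7 (not isolated)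
Conditions: Pd(PPh3)4 (5 mol %), Et2Zn, THF, 0 °C to rt; aq NH4Cl
Reagents that add atoms: none
Why: Palladium-catalysed umpolung allylation (Tamaru type): zerovalent palladium ionises 5 to a symmetrical 1,3-diarylallyl complex, Et2Zn transmetalates it to allylzinc 7, and 7 adds to 6 through a closed six-membered chair (Zimmerman–Traxler). The E allyl terminus and the equatorial aldehyde substituent give the 2,3-anti relation, and the aryl on the zinc-bearing carbon sits equatorial and leaves an (E)-styrene. The symmetry of the allyl unit removes any regiochemical choice.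

Step 5
Reactants: 8 (2R*,3S*,4E)-1-[(tert-butyldimethylsilyl)oxy]-3,5-bis(3,4-dimethoxyphenyl)pent-4-en-2-ol
Product: 9 (2R*,3S*,4E)-1-[(tert-butyldimethylsilyl)oxy]-3,5-bis(3,4-dimethoxyphenyl)pent-4-en-2-yl methanesulfonate (racemic; 2,3-anti)
Conditions: MsCl, Et3N, CH2Cl2, −10 °C
Reagents that add atoms: methanesulfonyl chloride, CS(=O)(=O)Cl
Why: O-Sulfonylation of the secondary alcohol; the C–O bond is not touched, so the carbinol configuration and the 2,3-anti relation are retained. Low temperature and a non-ionising solvent keep the β-aryl mesylate from solvolysing.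

Step 6
Reactants: 9 (2R*,3S*,4E)-1-[(tert-butyldimethylsilyl)oxy]-3,5-bis(3,4-dimethoxyphenyl)pent-4-en-2-yl methanesulfonate; 10 bis(pinacolato)diboron
Product: 12 pinacol [(1α,2α,3β,4β)-2,4-bis(3,4-dimethoxyphenyl)-3-{[(tert-butyldimethylsilyl)oxy]methyl}cyclobutyl]boronate (racemic), via β-borylalkylcopper 11 (not isolated)
Conditions: CuCl (10 mol %), dppp (10 mol %), KOtBu (1.2 equiv, slow addition), THF, 30 °C
Reagents that add atoms: none
Why: Copper-catalysed borylative cyclisation of a homoallylic sulfonate, the known stereospecific route to cyclobutylboronates, applied here to a more substituted chain. CuCl, dppp and KOtBu give a monovalent copper alkoxide that exchanges with 10 to a boryl–copper species, which adds syn across the (E)-styrene with boron on C4 and copper on the benzylic C5 to give 11. The C5–Cu bond then displaces the mesylate at C2 in a 4-exo-tet SN2 closure, with retention at C5 and inversion at C2, which forms the C5–C2 ring bond and closes the cyclobutane. Syn addition to the E alkene followed by retention places the aryl on C5 and boron on C4 cis, and inversion of the 2,3-anti mesylate places CH2OTBS cis to the aryl on C3 and trans to the aryl on C5. The relation of the two new centres to C3 is decided in the borylcupration: with the allylic hydrogen turned toward the incoming copper–diphosphine fragment, Bpin should reach C4 on the face opposite the sp3-branched CH(OMs)CH2OTBS arm, past the flat aryl ring, which puts boron trans to the aryl on C3. The alkylcopper from the other face could close only to an all-cis cyclobutane, which should be slow, so that material is expected to be lost as open-chain by-product and not to contaminate 12. Substitution must also outrun base-induced elimination across C2–C3, where the C3–H is benzylic and allylic; the alkoxide is therefore added slowly to an excess of 10, and the arm beside the mesylate is an ether with no acidic C–H.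

Step 7
Reactants: 12 pinacol [(1α,2α,3β,4β)-2,4-bis(3,4-dimethoxyphenyl)-3-{[(tert-butyldimethylsilyl)oxy]methyl}cyclobutyl]boronate
Product: 14 [(1α,2α,3β,4β)-3-{[(tert-butyldimethylsilyl)oxy]methyl}-2,4-bis(3,4-dimethoxyphenyl)cyclobutyl]methanol (racemic), via homologated pinacol boronate 13 (not isolated)
Conditions: BrCH2Cl, n-BuLi, THF, −78 °C to rt; then aq NaOH, H2O2, 0 °C
Reagents that add atoms: bromochloromethane, ClCBr; hydrogen peroxide, OO
Why: Matteson homologation; LiCH2Cl made in situ adds to boron and the cyclobutyl carbon migrates to the CH2 carbon with loss of chloride and retention of configuration, giving 13. Alkaline peroxide then oxidises the primary C–B bond to C–OH.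

Step 8
Reactants: 14 [(1α,2α,3β,4β)-3-{[(tert-butyldimethylsilyl)oxy]methyl}-2,4-bis(3,4-dimethoxyphenyl)cyclobutyl]methanol
Product: 15 [(1α,2α,3β,4β)-2,4-bis(3,4-dimethoxyphenyl)cyclobutane-1,3-diyl]dimethanol (centrosymmetric)
Conditions: TBAF, THF, 0 °C to rt; aq NH4Cl
Reagents that add atoms: none
Why: Fluoride cleavage of the primary silyl ether, driven by Si–F bond formation; no stereocentre is involved.

Step 9
Reactants: 15 [(1α,2α,3β,4β)-2,4-bis(3,4-dimethoxyphenyl)cyclobutane-1,3-diyl]dimethanol
Product: 16 (1α,2α,3β,4β)-2,4-bis(3,4-dimethoxyphenyl)cyclobutane-1,3-dicarboxylic acid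
Conditions: TEMPO (cat.), PhI(OAc)2, MeCN/H2O, rt
Reagents that add atoms: water, O
Why: TEMPO/PhI(OAc)2 oxidation (oxoammonium oxidation to the aldehyde, hydration by one water per carboxyl group, second oxidation) converts both primary alcohols to acids under near-neutral conditions that spare the electron-rich arenes and give the α-centres little chance to epimerise. The trans-1,3 relation of the arms rules out lactol or lactone formation.

Step 10
Reactants: 16 (1α,2α,3β,4β)-2,4-bis(3,4-dimethoxyphenyl)cyclobutane-1,3-dicarboxylic acid; 17 5,6-dihydropyridin-2(1H)-one (first of two equivalents)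
Product: 19 1,1'-{[(1α,2α,3β,4β)-2,4-bis(3,4-dimethoxyphenyl)cyclobutane-1,3-diyl]dicarbonyl}bis(5,6-dihydropyridin-2(1H)-one), via diacid dichloride 18 (not isolated)
Conditions: (COCl)2, DMF (cat.), CH2Cl2, 0 °C to rt; concentrate; then 17 (2.5 equiv), 4 Å MS, PhMe, 100 °C
Reagents that add atoms: 5,6-dihydropyridin-2(1H)-one (second equivalent of 17), O=C1NCCC=C1
Why: Acid chloride formation with (COCl)2 and catalytic DMF gives dichloride 18, and each of its two acyl chloride groups then N-acylates one molecule of lactam 17 under base-free thermal conditions with molecular sieves as the HCl sink, so two equivalents of 17 are built into 19. Without amine base no ketene can form, so both α-stereocentres are kept.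

## Compound list

1 | 3,4-dimethoxybenzaldehyde | COc1ccc(C=O)cc1OC | starting material
2 | 3,4-dimethoxyacetophenone | CC(=O)c1ccc(OC)c(OC)c1 | starting material
3 | (E)-1,3-bis(3,4-dimethoxyphenyl)prop-2-en-1-one | COc1ccc(/C=C/C(=O)c2ccc(OC)c(OC)c2)cc1OC | intermediate
4 | (E)-1,3-bis(3,4-dimethoxyphenyl)prop-2-en-1-ol, racemic | COc1ccc(/C=C/C(O)c2ccc(OC)c(OC)c2)cc1OC | intermediate
5 | (E)-1,3-bis(3,4-dimethoxyphenyl)allyl acetate, racemic | COc1ccc(/C=C/C(OC(C)=O)c2ccc(OC)c(OC)c2)cc1OC | intermediate
6 | (tert-butyldimethylsilyloxy)acetaldehyde | CC(C)(C)[Si](C)(C)OCC=O | starting material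
7 | ethyl[(E)-1,3-bis(3,4-dimethoxyphenyl)allyl]zinc | CC[Zn]C(/C=C/c1ccc(OC)c(OC)c1)c1ccc(OC)c(OC)c1 | intermediate (not isolated)
8 | (2R*,3S*,4E)-1-[(tert-butyldimethylsilyl)oxy]-3,5-bis(3,4-dimethoxyphenyl)pent-4-en-2-ol, racemic, 2,3-anti | COc1ccc(/C=C/[C@@H](c2ccc(OC)c(OC)c2)[C@@H](O)CO[Si](C)(C)C(C)(C)C)cc1OC | intermediate
9 | (2R*,3S*,4E)-1-[(tert-butyldimethylsilyl)oxy]-3,5-bis(3,4-dimethoxyphenyl)pent-4-en-2-yl methanesulfonate, racemic, 2,3-anti | COc1ccc(/C=C/[C@@H](c2ccc(OC)c(OC)c2)[C@@H](OS(C)(=O)=O)CO[Si](C)(C)C(C)(C)C)cc1OC | intermediate
10 | bis(pinacolato)diboron | CC1(C)OB(OC1(C)C)B1OC(C)(C)C(C)(C)O1 | starting material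
11 | β-borylalkylcopper from syn addition to 9 (copper on benzylic C5, Bpin on C4; dppp on copper written as a separate component) | COc1ccc(cc1OC)[C@@H]([Cu])[C@H](B2OC(C)(C)C(C)(C)O2)[C@@H](c2ccc(OC)c(OC)c2)[C@@H](OS(C)(=O)=O)CO[Si](C)(C)C(C)(C)C.c1ccc(cc1)P(CCCP(c1ccccc1)c1ccccc1)c1ccccc1 | intermediate (not isolated)
12 | pinacol [(1α,2α,3β,4β)-2,4-bis(3,4-dimethoxyphenyl)-3-{[(tert-butyldimethylsilyl)oxy]methyl}cyclobutyl]boronate, racemic (boron cis to the aryl on one neighbour, trans to the aryl on the other, trans to the silyloxymethyl arm) | COc1ccc(cc1OC)[C@H]1[C@H](CO[Si](C)(C)C(C)(C)C)[C@H](c2ccc(OC)c(OC)c2)[C@H]1B1OC(C)(C)C(C)(C)O1 | intermediate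
13 | pinacol {[(1α,2α,3β,4β)-2,4-bis(3,4-dimethoxyphenyl)-3-{[(tert-butyldimethylsilyl)oxy]methyl}cyclobutyl]methyl}boronate, racemic | COc1ccc(cc1OC)[C@H]1[C@H](CO[Si](C)(C)C(C)(C)C)[C@H](c2ccc(OC)c(OC)c2)[C@H]1CB1OC(C)(C)C(C)(C)O1 | intermediate (not isolated)
14 | [(1α,2α,3β,4β)-3-{[(tert-butyldimethylsilyl)oxy]methyl}-2,4-bis(3,4-dimethoxyphenyl)cyclobutyl]methanol, racemic | COc1ccc(cc1OC)[C@H]1[C@H](CO[Si](C)(C)C(C)(C)C)[C@H](c2ccc(OC)c(OC)c2)[C@H]1CO | intermediate
15 | [(1α,2α,3β,4β)-2,4-bis(3,4-dimethoxyphenyl)cyclobutane-1,3-diyl]dimethanol | COc1ccc(cc1OC)[C@H]1[C@H](CO)[C@H](c2ccc(OC)c(OC)c2)[C@H]1CO | intermediate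
16 | (1α,2α,3β,4β)-2,4-bis(3,4-dimethoxyphenyl)cyclobutane-1,3-dicarboxylic acid | COc1ccc(cc1OC)[C@H]1[C@H](C(=O)O)[C@H](c2ccc(OC)c(OC)c2)[C@H]1C(=O)O | intermediate
17 | 5,6-dihydropyridin-2(1H)-one | O=C1NCCC=C1 | starting material
18 | (1α,2α,3β,4β)-2,4-bis(3,4-dimethoxyphenyl)cyclobutane-1,3-dicarbonyl dichloride | COc1ccc(cc1OC)[C@H]1[C@H](C(=O)Cl)[C@H](c2ccc(OC)c(OC)c2)[C@H]1C(=O)Cl | intermediate (not isolated)
19 | 1,1'-{[(1α,2α,3β,4β)-2,4-bis(3,4-dimethoxyphenyl)cyclobutane-1,3-diyl]dicarbonyl}bis(5,6-dihydropyridin-2(1H)-one) | COc1ccc([C@H]2[C@H](C(=O)N3CCC=CC3=O)[C@H](c3ccc(OC)c(OC)c3)[C@H]2C(=O)N2CCC=CC2=O)cc1OC | target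

## Step count and risks

Total steps: 10. Longest linear sequence: 10 (from 1 or 2 to 19).

**Step 6 (key step).** Three things can go wrong.
- The allylic stereocentre may discriminate poorly between the alkene faces. The alkene is E-disubstituted, so allylic strain is weak, and part of the material would enter the unproductive all-cis manifold.
- The alkoxide may remove the benzylic-allylic C3–H and eliminate the mesylate to a conjugated diene before cyclisation.
- The boryl–copper may insert slowly into an electron-rich, β-branched styrene.

Fallback: set out from 1. Knoevenagel–Doebner condensation with malonic acid (pyridine, piperidine) should give (E)-3,4-dimethoxycinnamic acid F1. Irradiation of crystalline F1 in a head-to-tail packed form (topochemical [2+2] photodimerisation, the classical entry to centrosymmetric truxillic acids) should give diacid 16, where the route is rejoined before step 10. This trades designed stereocontrol for dependence on crystal packing, which must be checked for F1.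

**Step 4.** The allylzinc transition state may be too loose, eroding the anti preference or the E geometry. β-Hydride transfer from an ethyl group may also reduce the allyl–palladium complex before transmetalation.

Fallback: set out from 4. Methyl chloroformate and pyridine give (E)-1,3-bis(3,4-dimethoxyphenyl)allyl methyl carbonate F2. Copper-catalysed boryl substitution (CuCl, Xantphos, catalytic KOtBu, 10) gives pinacol (E)-1,3-bis(3,4-dimethoxyphenyl)allylboronate F3. Treatment with n-BuLi and then trifluoroacetic anhydride converts F3 into the B-butyl borinic ester F4, which adds to 6 at −78 °C through a tight boron-centred chair that favours the anti, E product. The route is rejoined at 8.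

**Step 7.** The short-lived LiCH2Cl may decompose faster than it is captured by a secondary boronate flanked by two aryl-bearing carbons. Unreacted 12 would then be oxidised to the cyclobutanol.

Fallback: set out from 12. Zweifel olefination (vinylmagnesium bromide; then I2; then NaOMe) uses a stable nucleophile in excess and should give, with retention, the vinylcyclobutane F5. Oxidative cleavage (OsO4 cat., NaIO4, 2,6-lutidine) gives the cyclobutanecarbaldehyde F6, which is reduced at once with NaBH4 to 14, where the route is rejoined.

**Step 10.** The second acylation of a weak nitrogen nucleophile by a hindered acid chloride may stall at the mono-imide. Prolonged heating may also degrade the enone lactam or epimerise an α-centre.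

Fallback: set out from 16. Amide coupling with but-3-en-1-amine (EDC, HOBt) gives the bis(N-but-3-enyl)amide F7, so the hindered carbonyl meets a strong nucleophile. Deprotonation with LiHMDS and N-acylation with unhindered acryloyl chloride at −78 °C gives the bis(N-acryloyl) imide F8. Ring-closing metathesis with second-generation Grubbs catalyst then closes both dihydropyridinone rings, and the route is rejoined at 19.

## Further compounds

F1 | step 6 | (E)-3,4-dimethoxycinnamic acid | COc1ccc(/C=C/C(=O)O)cc1OC
F2 | step 4 | (E)-1,3-bis(3,4-dimethoxyphenyl)allyl methyl carbonate, racemic | COC(=O)OC(/C=C/c1ccc(OC)c(OC)c1)c1ccc(OC)c(OC)c1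
F3 | step 4 | pinacol (E)-1,3-bis(3,4-dimethoxyphenyl)allylboronate, racemic | COc1ccc(/C=C/C(B2OC(C)(C)C(C)(C)O2)c2ccc(OC)c(OC)c2)cc1OC
F4 | step 4 | B-butyl borinic ester from F3 (pinacol oxygen trifluoroacetylated) | CCCCB(OC(C)(C)C(C)(C)OC(=O)C(F)(F)F)C(/C=C/c1ccc(OC)c(OC)c1)c1ccc(OC)c(OC)c1
F5 | step 7 | tert-butyl{[(1α,2α,3β,4β)-2,4-bis(3,4-dimethoxyphenyl)-3-vinylcyclobutyl]methoxy}dimethylsilane, racemic | COc1ccc(cc1OC)[C@H]1[C@H](CO[Si](C)(C)C(C)(C)C)[C@H](c2ccc(OC)c(OC)c2)[C@H]1C=C
F6 | step 7 | (1α,2α,3β,4β)-3-{[(tert-butyldimethylsilyl)oxy]methyl}-2,4-bis(3,4-dimethoxyphenyl)cyclobutane-1-carbaldehyde, racemic | COc1ccc(cc1OC)[C@H]1[C@H](CO[Si](C)(C)C(C)(C)C)[C@H](c2ccc(OC)c(OC)c2)[C@H]1C=O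
F7 | step 10 | (1α,2α,3β,4β)-N,N'-di(but-3-en-1-yl)-2,4-bis(3,4-dimethoxyphenyl)cyclobutane-1,3-dicarboxamide | COc1ccc(cc1OC)[C@H]1[C@H](C(=O)NCCC=C)[C@H](c2ccc(OC)c(OC)c2)[C@H]1C(=O)NCCC=C
F8 | step 10 | (1α,2α,3β,4β)-N,N'-diacryloyl-N,N'-di(but-3-en-1-yl)-2,4-bis(3,4-dimethoxyphenyl)cyclobutane-1,3-dicarboxamide | COc1ccc(cc1OC)[C@H]1[C@H](C(=O)N(CCC=C)C(=O)C=C)[C@H](c2ccc(OC)c(OC)c2)[C@H]1C(=O)N(CCC=C)C(=O)C=C
A1 | alternative 1 | cyclobutane-1,2,3,4-tetracarboxylic dianhydride, cis,trans,cis | O=C1OC(=O)[C@H]2[C@@H]1[C@@H]1C(=O)OC(=O)[C@H]21
A2 | alternative 1 | (1α,2α,3β,4β)-2,4-bis(2-oxo-5,6-dihydropyridine-1(2H)-carbonyl)cyclobutane-1,3-dicarboxylic acid | OC(=O)[C@H]1[C@H](C(=O)N2CCC=CC2=O)[C@H](C(O)=O)[C@H]1C(=O)N1CCC=CC1=O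
A3 | alternative 2 | dimethyl (1α,2α,3β,4β)-2,4-bis[(E)-2-nitrovinyl]cyclobutane-1,3-dicarboxylate | [O-][N+](=O)/C=C/[C@H]1[C@H](C(=O)OC)[C@H](/C=C/[N+](=O)[O-])[C@H]1C(=O)OC
A4 | alternative 2 | 2,3-dimethoxybuta-1,3-diene | C=C(OC)C(OC)=C
A5 | alternative 2 | dimethyl 2,4-bis(3,4-dimethoxy-6-nitrocyclohex-3-en-1-yl)cyclobutane-1,3-dicarboxylate (cyclohexene centres undefined) | COC1=C(OC)CC([N+](=O)[O-])C(C1)[C@H]1[C@H](C(=O)OC)[C@H](C2CC(OC)=C(OC)CC2[N+](=O)[O-])[C@H]1C(=O)OC
A6 | alternative 3 | 6,7-dimethoxycoumarin | COc1cc2ccc(=O)oc2cc1OC
A7 | alternative 3 | anti head-to-tail cyclodimer of 6,7-dimethoxycoumarin | O=C4Oc5cc(OC)c(OC)cc5[C@H]1[C@H](C(=O)Oc6cc(OC)c(OC)cc67)[C@H]7[C@H]14
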